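## Structural features

The target is a germacrane lactone: a ten-membered carbocycle (C1–C10) in which one oxygen joins C1 and C4, so that C1–C2–C3–C4–O is an oxolane inside an 11-oxabicyclo[6.2.1]undecane. A butenolide is fused at C6–C7: the lactone oxygen sits on C6, C7=C11 lies in the lactone, C12 is the carbonyl, C11 carries the acetoxymethyl carbon C13, and an exocyclic C5=C6 enol-lactone bond (C4 cis to C7) makes C4 a tertiary allylic ether carbon. There are four stereocentres: C10 (tertiary alcohol, R) is bonded to C1 (ether CH, S), C4 (S) faces C1 across the oxolane, and C8 (angelate, S) is one methylene from C10 and next to the tetrasubstituted C7. C1 and C4 carry like descriptors, which puts the C1–C10 and C4–C5 bonds on opposite faces of the oxolane, so the six-carbon bridge must be drawn across the five-membered ring; this, more than the medium ring, is the real difficulty. Fragile groups are the angelate (Z to E isomerisation), the enol lactone and allylic acetate (bases, nucleophiles), the tertiary allylic C4–O bond (acid) and, before the bridge exists, the medium ring with its transannular reactivity. The key step uses the carbocycle itself: C6 is at the ketone level, 1,5 to the C1–C10 pair (an E alkene before the ether is closed), and C8 beside C9 is oxygenated. That is the pattern left by an oxy-Cope ring expansion that makes C8–C9 and breaks a temporary C1–C6 bond.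

## Logic of the disconnections

31 is cut at the C8–O acyl bond into 28 and 29. The Z ester isomerises easily, so it is attached last. The forward step must esterify only the secondary hydroxyl and must not touch the Z geometry.

28 is traced through 27 to 26 by exchanging the C13 acetate and the C8 ether. 26 has a primary and a tertiary hydroxyl, so acetylation is selective. The ether cleavage must spare the dienolide.

26 is cut at O–C1. The C1–O bond and the C10 hydroxyl both come from one epoxide in 24 (through 25). This turns the bicycle into a monocycle and traces C1 and C10 to a single alkene face. The demand is a (1R,10R) epoxide and a 5-exo opening with inversion that forms the trans-disposed bridge.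

24 is cut at the lactone O–C12 bond and then at C7=C11, through 22, to 17 and 20. This removes the butenolide and leaves a ketone. The forward steps need enolisation at C7 and not at C5, an alkene geometry that lets the acid reach the C6 oxygen, and no strong acid while the epoxide is present.

17 goes back to 16 by removal of the epoxide oxygen. Reagent control sets the face while the functionality is still robust.

16 is the product of the key step. Cutting C8–C9 and reconnecting C1–C6 gives 13. The ten-membered ring becomes a cyclohexanol, C8 is traced to the geometry of an enol ether, and the E alkene to a chair. The demand is trans-diequatorial alkenyl groups and an E enol ether.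

13 is cut at C6–C7 into 7 and 10 (through 11 and 12). Addition must come from the equatorial side, and the alkyne must be reduced to the E enol ether. 10 comes from 8 and 9.

7 is traced through 6, 5, 4 and 3 to 2 and 1. The future C4 oxygen is placed cis to the isopropenyl group by a hydroxyl-directed epoxidation, so the carbon next to the ketone never has to be epimerised. The demand is a cis-selective 1,2-reduction of 2.

20 comes from 18 through 19 by silylation and cleavage of the alkene.

## Other disconnections considered

Alternative 1: The cut is C7–C8. In the forward step butyllithium exchanges tin for lithium at C8 of the thirteen-membered stannyl ether A1, and the α-alkoxy carbanion undergoes a [2,3] Wittig–Still shift that forms C7–C8, breaks O–C12 and contracts the ring to the ten-membered alcohol A2.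
- In its favour: the oxolane is already in A1, where it can be made on an open chain. The strained bridge is then imposed by a strongly driven carbanion rearrangement and not by a transannular substitution; on this point it is better than the chosen plan. C7 and C8 are set together in a concerted shift. Precedent for macrocyclic [2,3] ring contractions is equal to that for the oxy-Cope expansion.
- Against it here: A2 is far from the target in oxidation level (C12 methylene to lactone carbonyl, C7–H to C7=C11, ketal to enol lactone). A1 needs a macro-etherification with a stannyl carbinol and a defined allyl ether geometry.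
- Comparison: the mechanism is equally reliable, the bridge is handled better, but the step count is clearly higher.

Alternative 2: The cuts are C11–C12 and C12–O. Pd(PPh3)4 (zerovalent palladium) inserts into the C11–I bond of the (Z)-β-iodoenone A3, CO inserts, and the enol oxygen of the C6 ketone captures the acylpalladium to give the butenolide A4 with C5=C6.
- In its favour: the lactone and the enol double bond form in one operation under neutral conditions, and the C7=C11 geometry is fixed in the iodide. On this point it is better than the two-step pyruvate annulation of the chosen plan.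
- Against it here: it leaves the ten-membered ring, the bridge and C8 unsolved. A3 needs a stereodefined tetrasubstituted iodoalkene on a ring that already carries the strained ether, and the ketone must enolise toward C5 during the capture.
- Comparison: it is complementary to the chosen plan and not a replacement. Overall step economy is at best equal.

Alternative 3: The cut is C5=C6. KOH on alumina with CBr2F2 halogenates C6 of the eleven-membered sulfone A5, the C5 carbanion closes the episulfone, and loss of SO2 gives A6 (Ramberg–Bäcklund contraction).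
- In its favour: the sensitive enol-lactone alkene is made last. The eleven-membered thia ring closes easily, and the oxolane and butenolide can be built on open chains, so the bridge problem again becomes a driven ring contraction; on this point it is better than the chosen plan. Precedent for medium-ring alkenes is equal.
- Against it here: strong base meets a butenolide and a free alcohol. A γ-sulfonyl butenolide can lose sulfinate instead. The alkene geometry from the episulfone is not controlled, and C8 is not addressed.
- Comparison: the alkene-forming mechanism is sound, but the route to A5 is long and step economy is worse.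

Key step: step 9

Remark 1: the descriptors of the target SMILES are followed literally (1S,4S,8S,10R, germacrane numbering), so C5 and C10 lie on opposite faces of the oxolane; step 15 is designed for this arrangement and is the step most at risk after the key step.
Remark 2: 13 and 16 were checked against the chair transition state and against C4 and C8 of 31 and need no change. The isopropenyl-bearing carbon of 13 has the spatial arrangement of (R)-limonene, so the (R) series is used, starting from dienol 1, which is assumed to be purchasable (it is made from (R)-limonene oxide).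
Remark 3: triethylsilyl is used on the C4 oxygen because it must leave under mild acid in step 15. Germacrane numbering is used for all ring-expanded compounds.

Step 1
Reactants: 1 (1S,4R)-1-methyl-4-(prop-1-en-2-yl)cyclohex-2-en-1-ol
Product: 2 (6S)-3-methyl-6-(prop-1-en-2-yl)cyclohex-2-en-1-one
Conditions: pyridinium chlorochromate (C5H5NH[CrO3Cl]), NaOAc, CH2Cl2, 25 °C
Reagents that add atoms: none
Why: Babler–Dauben oxidative transposition: the chromate ester of the tertiary allylic alcohol shifts [3,3] and the secondary chromate is oxidised to the enone; the isopropenyl-bearing centre is untouched and the acetate buffer keeps the isopropenyl group out of conjugation.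

Step 2
Reactants: 2 (6S)-3-methyl-6-(prop-1-en-2-yl)cyclohex-2-en-1-one
Product: 3 (1S,6S)-3-methyl-6-(prop-1-en-2-yl)cyclohex-2-en-1-ol (hydroxyl cis to isopropenyl)
Conditions: LiBH(s-Bu)3, THF, −78 °C
Reagents that add atoms: none
Why: 1,2-reduction of a β,β-disubstituted enone by a bulky borohydride; hydride arrives anti to the neighbouring isopropenyl group, so the hydroxyl is cis to it and can direct the next step.

Step 3
Reactants: 3 (1S,6S)-3-methyl-6-(prop-1-en-2-yl)cyclohex-2-en-1-ol
Product: 4 (1R,2R,3S,6S)-6-methyl-3-(prop-1-en-2-yl)-7-oxabicyclo[4.1.0]heptan-2-ol (epoxide, hydroxyl and isopropenyl all cis)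
Conditions: VO(acac)2 (2 mol%), t-BuOOH, CH2Cl2, 0 °C
Reagents that add atoms: tert-butyl hydroperoxide CC(C)(C)OO
Why: Hydroxyl-directed vanadium-catalysed epoxidation of an allylic alcohol delivers oxygen on the hydroxyl face (as with carveol), which fixes the future C4 oxygen cis to the isopropenyl group; the merely homoallylic isopropenyl alkene reacts far more slowly.

Step 4
Reactants: 4 (1R,2R,3S,6S)-6-methyl-3-(prop-1-en-2-yl)-7-oxabicyclo[4.1.0]heptan-2-ol
Product: 5 (1S,3S,4S)-1-methyl-4-(prop-1-en-2-yl)cyclohexane-1,3-diol
Conditions: LiAlH4, THF, 0 → 25 °C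
Reagents that add atoms: none
Why: Hydride opens the trisubstituted epoxide at its secondary carbon in the trans-diaxial (Fürst–Plattner) sense, leaving the oxygen on the methyl-bearing carbon as the tertiary alcohol with the configuration set in step 3.

Step 5
Reactants: 5 (1S,3S,4S)-1-methyl-4-(prop-1-en-2-yl)cyclohexane-1,3-diol
Product: 6 (2S,5S)-5-hydroxy-5-methyl-2-(prop-1-en-2-yl)cyclohexan-1-one
Conditions: Dess–Martin periodinane, NaHCO3, CH2Cl2, 0 → 25 °C
Reagents that add atoms: none
Why: Only the secondary alcohol can be oxidised; the buffered, non-basic medium avoids retro-aldol cleavage and dehydration of the β-hydroxy ketone, and the α-centre already holds the favoured equatorial isopropenyl group.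

Step 6
Reactants: 6 (2S,5S)-5-hydroxy-5-methyl-2-(prop-1-en-2-yl)cyclohexan-1-one
Product: 7 (2S,5S)-5-methyl-2-(prop-1-en-2-yl)-5-(triethylsilyloxy)cyclohexan-1-one
Conditions: Et3SiOTf, 2,6-lutidine, CH2Cl2, −78 → −40 °C
Reagents that add atoms: triethylsilyl trifluoromethanesulfonate CC[Si](CC)(CC)OS(=O)(=O)C(F)(F)F
Why: Silyl triflate silylation of a hindered tertiary alcohol; the ether masks the β-hydroxyl through the basic steps and, being axial in the favoured chair, later shields the axial face of the ketone.

Step 7
Reactants: 8 4-methoxybenzyl alcohol; 9 trichloroethylene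
Product: 10 (E)-1,2-dichlorovinyl 4-methoxybenzyl ether
Conditions: KH, THF, 0 °C; 9, −50 → 25 °C
Reagents that add atoms: none
Why: First stage of Greene's alkynyl ether synthesis: the potassium alkoxide replaces the geminal chloride of trichloroethylene in a net substitution and gives a storable precursor of the alkoxyacetylide.

Step 8
Reactants: 7 (2S,5S)-5-methyl-2-(prop-1-en-2-yl)-5-(triethylsilyloxy)cyclohexan-1-one; 10 (E)-1,2-dichlorovinyl 4-methoxybenzyl ether
Product: 13 (1S,2S,5S)-1-[(E)-2-(4-methoxybenzyloxy)ethenyl]-5-methyl-2-(prop-1-en-2-yl)-5-(triethylsilyloxy)cyclohexan-1-ol, via lithium alkoxyacetylide 11 (not isolated), via lithium propargylic alkoxide 12 (not isolated)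
Conditions: 10, n-BuLi (2.1 equiv), THF, −78 → −40 °C; 7, −78 °C; LiAlH4, −78 → 0 °C; basic aqueous work-up
Reagents that add atoms: none
Why: Dehydrochlorination and lithiation of 10 give acetylide 11, which adds to the ketone from the equatorial side because the axial silyloxy group blocks the axial path (as in 3,3,5-trimethylcyclohexanone), so the new chain is trans to isopropenyl and the hydroxyl is axial. Alkoxide-directed trans-hydroalumination of the alkynyl ether (Arens-type reduction of alkoxyethynyl carbinols) then gives the E enol ether; 12 is kept cold to avoid the sigmatropic shift known for benzyl alkynyl ethers.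

Step 9
Reactants: 13 (1S,2S,5S)-1-[(E)-2-(4-methoxybenzyloxy)ethenyl]-5-methyl-2-(prop-1-en-2-yl)-5-(triethylsilyloxy)cyclohexan-1-ol
Product: 16 (3S,9S,5E)-3-(4-methoxybenzyloxy)-5,9-dimethyl-9-(triethylsilyloxy)cyclodec-5-en-1-one (germacrane numbering: C6 ketone, 8S ether, 4S silyl ether, E-C1=C10), via potassium alkoxide 14 (not isolated), via potassium enolate 15 (not isolated)
Conditions: KH, 18-crown-6, THF, 0 → 25 °C; then −78 °C, aq. NH4Cl
Reagents that add atoms: none
Why: KH with the crown ether gives the free alkoxide 14, whose anionic oxy-Cope rearrangement ([3,3] shift, the known ring expansion of trans-1,2-dialkenylcyclohexanols to (E)-cyclodec-5-enones) forms C8–C9 and breaks the C1–C6 bond. The ten-membered ring arises by ring expansion and not by end-to-end closure: the cyclohexane opens through a chair-like six-centre transition state trans-fused to the cyclohexane chair, with both alkenyl groups equatorial. C8 is the only new stereocentre: the E enol ether places the 4-methoxybenzyloxy group pseudo-equatorial in that chair, and the carbinol configuration from step 8 decides which face of the enol ether meets the isopropenyl terminus, so C8 forms S. The same chair converts the equatorial C1–C2 bond into the E C1=C10 alkene and gives the C6–C7 enolate 15, protonated at C7 in the cold quench. The step needs chair over boat, secured by the trans-diequatorial alkenyl groups. It also needs enolate 15 to keep its C8 alkoxide, for which the temperature is kept as low as the shift allows. Migration of the silyl group between the two syn-axial oxygens is tolerated because only 14 can rearrange.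

Step 10
Reactants: 16 (3S,9S,5E)-3-(4-methoxybenzyloxy)-5,9-dimethyl-9-(triethylsilyloxy)cyclodec-5-en-1-one
Product: 17 the (1R,10R)-1,10-epoxide of 16 (trans epoxide in place of C1=C10; 4S and 8S unchanged)
Conditions: D-fructose-derived Shi ketone (1,2:4,5-di-O-isopropylidene-β-D-erythro-2,3-hexodiulo-2,6-pyranose, 30 mol%), KHSO5 (as Oxone), K2CO3, Bu4NHSO4, MeCN/CH2(OMe)2/aq. Na2B4O7 buffer, 0 °C
Reagents that add atoms: potassium peroxymonosulfate [K+].[O-]S(=O)(=O)OO
Why: Shi epoxidation: the chiral dioxirane transfers oxygen to E-trisubstituted alkenes through a spiro transition state, and the D-fructose-derived ketone gives the R,R epoxide, here (1R,10R). Only the outer face of the ring alkene is open, and in the conformer left by the ring expansion that outer face is the same one, so reagent and substrate should agree; ketone, silyl ether and benzyl ether are inert at 0 °C.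

Step 11
Reactants: 18 methyl 2-(hydroxymethyl)acrylate
Product: 19 methyl 2-[(triethylsilyloxy)methyl]acrylate
Conditions: Et3SiCl, imidazole, CH2Cl2, 0 °C
Reagents that add atoms: chlorotriethylsilane CC[Si](CC)(CC)Cl
Why: Standard silylation of a primary alcohol; the triethylsilyl group is chosen so that it leaves together with the C4 silyl ether in step 15.

Step 12
Reactants: 19 methyl 2-[(triethylsilyloxy)methyl]acrylate
Product: 20 methyl 2-oxo-3-(triethylsilyloxy)propanoate
Conditions: O3, CH2Cl2, −78 °C; Me2S, −78 → 25 °C
Reagents that add atoms: ozone [O-][O+]=O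
Why: Ozonolysis of the 1,1-disubstituted alkene with reductive work-up gives the α-keto ester and formaldehyde; the reagent is dried azeotropically and used at once.

Step 13
Reactants: 17 the (1R,10R)-1,10-epoxide of 16; 20 methyl 2-oxo-3-(triethylsilyloxy)propanoate
Product: 22 methyl (Z)-keto enoate: 17 carrying at C7 the exocyclic alkene C7=C11(CO2Me)(CH2OSiEt3) with the ester cis to the C6 ketone, via tertiary aldol acetate 21 (not isolated)
Conditions: LiN(i-Pr)2, THF, −78 °C; 20, −78 °C; Ac2O, −78 → 0 °C; DBU, 0 → 25 °C
Reagents that add atoms: none
Why: Kinetic deprotonation occurs at C7, away from the fully substituted C4 (as in 3,3-disubstituted cyclohexanones), and the lithium enolate adds to the ketone carbonyl of 20 (pyruvate aldol, added cold to outrun proton transfer). Acetylation of the tertiary aldolate and DBU-induced E1cB loss of acetate, a far better leaving group than the C8 alkoxide, give the ene-1,4-dicarbonyl unit; its Z and E isomers interconvert under the amine base and Z is drawn because only it can lactonise.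

Step 14
Reactants: 22 methyl (Z)-keto enoate
Product: 24 (1R,10R)-1,10-epoxy-8S-(4-methoxybenzyloxy)-4S,13-bis(triethylsilyloxy)germacra-5,7(11)-dien-12,6-olide (C4 cis to C7 across C5=C6), via keto acid 23 (not isolated)
Conditions: LiOH, THF/H2O, 0 °C; HCl to pH 4, extraction; Ac2O, Et3N, DMAP (cat.), CH2Cl2, 0 → 25 °C
Reagents that add atoms: none
Why: Saponification of the activated methyl ester, then enol lactonisation of the γ-keto acid through its mixed anhydride (the classical anhydride/base closure of γ-keto acids): the ketone can enolise only toward C5, and O-acylation of that enol closes the butenolide and creates C5=C6. The isomer with C4 on the C7 side keeps the C4–C8 segment folded as the later bridge requires; the other isomer would need correction (see the risks).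

Step 15
Reactants: 24 epoxy bis-silyl butenolide
Product: 26 (1S,4S,8S,10R)-1,4-epoxy-10,13-dihydroxy-8-(4-methoxybenzyloxy)germacra-5,7(11)-dien-12,6-olide, via epoxy diol 25 (not isolated)
Conditions: PPTS, CH2Cl2/MeOH (10:1), 0 → 25 °C
Reagents that add atoms: none
Why: Mild acid methanolysis removes both triethylsilyl ethers and activates the epoxide; the C4 hydroxyl, which in the conformer inherited from the ring expansion lies over the inner face of C1 opposite the epoxide oxygen, opens the epoxide at C1 in a 5-exo closure with inversion (Kishi-type epoxy alcohol cyclisation, as in the furanoid linalool oxides). This sets 1S and releases the 10R tertiary alcohol; the weak acid and the short tether favour 5-exo attack at C1 over 6-endo attack at the tertiary C10.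

Step 16
Reactants: 26 bridged diol
Product: 27 (1S,4S,8S,10R)-13-acetoxy-1,4-epoxy-10-hydroxy-8-(4-methoxybenzyloxy)germacra-5,7(11)-dien-12,6-olide
Conditions: Ac2O, pyridine, CH2Cl2, 0 °C
Reagents that add atoms: acetic anhydride CC(=O)OC(C)=O
Why: Acetylation of the primary allylic alcohol; the tertiary C10 hydroxyl does not react without a stronger catalyst.

Step 17
Reactants: 27 the 13-acetate
Product: 28 (1S,4S,8S,10R)-13-acetoxy-1,4-epoxy-8,10-dihydroxygermacra-5,7(11)-dien-12,6-olide
Conditions: DDQ, CH2Cl2/pH 7 buffer, 0 °C
Reagents that add atoms: none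
Why: Oxidative cleavage of the 4-methoxybenzyl ether by hydride abstraction; the electron-poor dienolide, the acetate and the tertiary alcohol are not oxidised.

Step 18
Reactants: 28 the C8 alcohol; 29 angelic acid
Product: 31 the target, (1S,4S,8S,10R)-13-acetoxy-8-angeloyloxy-1,4-epoxy-10-hydroxygermacra-5,7(11)-dien-12,6-olide, via mixed anhydride 30 (not isolated)
Conditions: 29, 2,4,6-Cl3C6H2COCl, Et3N, toluene, 25 °C; then 28, 80 °C
Reagents that add atoms: none
Why: Yamaguchi esterification through the trichlorobenzoyl mixed anhydride without a nucleophilic catalyst is the established way to make angelates without Z to E isomerisation; only the secondary allylic hydroxyl is acylated and C8 keeps its configuration.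

Compound list
1 | (1S,4R)-1-methyl-4-(prop-1-en-2-yl)cyclohex-2-en-1-ol | C1=C[C@@](C)(O)CC[C@H]1C(C)=C | starting material
2 | (6S)-3-methyl-6-(prop-1-en-2-yl)cyclohex-2-en-1-one | O=C1C=C(C)CC[C@H]1C(C)=C | intermediate
3 | (1S,6S)-3-methyl-6-(prop-1-en-2-yl)cyclohex-2-en-1-ol | O[C@H]1C=C(C)CC[C@H]1C(C)=C | intermediate
4 | (1R,2R,3S,6S)-6-methyl-3-(prop-1-en-2-yl)-7-oxabicyclo[4.1.0]heptan-2-ol | O[C@H]1[C@H]2O[C@@]2(C)CC[C@H]1C(C)=C | intermediate
5 | (1S,3S,4S)-1-methyl-4-(prop-1-en-2-yl)cyclohexane-1,3-diol | O[C@H]1C[C@@](C)(O)CC[C@H]1C(C)=C | intermediate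
6 | (2S,5S)-5-hydroxy-5-methyl-2-(prop-1-en-2-yl)cyclohexan-1-one | O=C1C[C@@](C)(O)CC[C@H]1C(C)=C | intermediate
7 | (2S,5S)-5-methyl-2-(prop-1-en-2-yl)-5-(triethylsilyloxy)cyclohexan-1-one | O=C1C[C@@](C)(O[Si](CC)(CC)CC)CC[C@H]1C(C)=C | intermediate
8 | 4-methoxybenzyl alcohol | COc1ccc(CO)cc1 | starting material
9 | trichloroethylene | ClC=C(Cl)Cl | starting material
10 | (E)-1,2-dichlorovinyl 4-methoxybenzyl ether | COc1ccc(CO/C(Cl)=C\Cl)cc1 | intermediate
11 | lithium (4-methoxybenzyloxy)acetylide | [Li+].[C-]#COCc1ccc(OC)cc1 | intermediate
12 | lithium alkoxide of (1S,2S,5S)-1-[(4-methoxybenzyloxy)ethynyl]-5-methyl-2-(prop-1-en-2-yl)-5-(triethylsilyloxy)cyclohexan-1-ol | [Li+].[O-][C@@]1(C#COCc2ccc(OC)cc2)C[C@@](C)(O[Si](CC)(CC)CC)CC[C@H]1C(C)=C | intermediate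
13 | (1S,2S,5S)-1-[(E)-2-(4-methoxybenzyloxy)ethenyl]-5-methyl-2-(prop-1-en-2-yl)-5-(triethylsilyloxy)cyclohexan-1-ol | O[C@@]1(/C=C/OCc2ccc(OC)cc2)C[C@@](C)(O[Si](CC)(CC)CC)CC[C@H]1C(C)=C | intermediate
14 | potassium alkoxide of 13 | [K+].[O-][C@@]1(/C=C/OCc2ccc(OC)cc2)C[C@@](C)(O[Si](CC)(CC)CC)CC[C@H]1C(C)=C | intermediate
15 | potassium C6–C7 enolate of 16 | [K+].[O-]/C1=C\[C@@H](OCc2ccc(OC)cc2)C/C(C)=C/CC[C@](C)(O[Si](CC)(CC)CC)C1 | intermediate
16 | (3S,9S,5E)-3-(4-methoxybenzyloxy)-5,9-dimethyl-9-(triethylsilyloxy)cyclodec-5-en-1-one | COc1ccc(CO[C@H]2C/C(C)=C/CC[C@](C)(O[Si](CC)(CC)CC)CC(=O)C2)cc1 | intermediate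
17 | (1R,10R)-1,10-epoxide of 16 | COc1ccc(CO[C@H]2C[C@@]3(C)O[C@@H]3CC[C@](C)(O[Si](CC)(CC)CC)CC(=O)C2)cc1 | intermediate
18 | methyl 2-(hydroxymethyl)acrylate | C=C(CO)C(=O)OC | starting material
19 | methyl 2-[(triethylsilyloxy)methyl]acrylate | C=C(CO[Si](CC)(CC)CC)C(=O)OC | intermediate
20 | methyl 2-oxo-3-(triethylsilyloxy)propanoate | COC(=O)C(=O)CO[Si](CC)(CC)CC | intermediate
21 | tertiary aldol acetate of 17 and 20 (mixture at C7 and C11) | COc1ccc(CO[C@H]2C[C@@]3(C)O[C@@H]3CC[C@](C)(O[Si](CC)(CC)CC)CC(=O)C2C(CO[Si](CC)(CC)CC)(OC(C)=O)C(=O)OC)cc1 | intermediate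
22 | methyl (Z)-keto enoate (C7=C11, ester cis to the C6 ketone) | COc1ccc(CO[C@H]2C[C@@]3(C)O[C@@H]3CC[C@](C)(O[Si](CC)(CC)CC)CC(=O)/C2=C(\C(=O)OC)CO[Si](CC)(CC)CC)cc1 | intermediate
23 | (Z)-keto acid from 22 | COc1ccc(CO[C@H]2C[C@@]3(C)O[C@@H]3CC[C@](C)(O[Si](CC)(CC)CC)CC(=O)/C2=C(\C(=O)O)CO[Si](CC)(CC)CC)cc1 | intermediate
24 | (1R,10R)-1,10-epoxy-8S-(4-methoxybenzyloxy)-4S,13-bis(triethylsilyloxy)germacra-5,7(11)-dien-12,6-olide | COc1ccc(CO[C@H]2C[C@@]3(C)O[C@@H]3CC[C@](C)(O[Si](CC)(CC)CC)/C=C4/OC(=O)C(CO[Si](CC)(CC)CC)=C24)cc1 | intermediate
25 | epoxy diol from 24 (4-OH, 13-OH) | COc1ccc(CO[C@H]2C[C@@]3(C)O[C@@H]3CC[C@](C)(O)/C=C4/OC(=O)C(CO)=C24)cc1 | intermediate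
26 | (1S,4S,8S,10R)-1,4-epoxy-10,13-dihydroxy-8-(4-methoxybenzyloxy)germacra-5,7(11)-dien-12,6-olide | COc1ccc(CO[C@H]2C[C@@](C)(O)[C@@H]3CC[C@@](C)(/C=C4/OC(=O)C(CO)=C24)O3)cc1 | intermediate
27 | 13-acetate of 26 | COc1ccc(CO[C@H]2C[C@@](C)(O)[C@@H]3CC[C@@](C)(/C=C4/OC(=O)C(COC(C)=O)=C24)O3)cc1 | intermediate
28 | (1S,4S,8S,10R)-13-acetoxy-1,4-epoxy-8,10-dihydroxygermacra-5,7(11)-dien-12,6-olide | O[C@H]1C[C@@](C)(O)[C@@H]2CC[C@@](C)(/C=C3/OC(=O)C(COC(C)=O)=C31)O2 | intermediate
29 | angelic acid | C/C=C(/C)C(=O)O | starting material
30 | angelic 2,4,6-trichlorobenzoic anhydride | C/C=C(/C)C(=O)OC(=O)c1c(Cl)cc(Cl)cc1Cl | intermediate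
31 | CNP0162854.1 | C/C=C(/C)C(=O)O[C@H]1C[C@@](C)(O)[C@@H]2CC[C@@](C)(/C=C3/OC(=O)C(COC(C)=O)=C31)O2 | target

Total step count: 18. Longest linear sequence: 15 steps (1–6, 8–10, 13–18); steps 7, 11 and 12 prepare the two side reagents.

Least certain steps

Step 9 (key step). The most likely failure is loss of the C8 alkoxide from enolate 15 by E1cB elimination, because the naked potassium enolate carries the leaving group in the β position at the temperature the shift needs. A second possibility is that the anion rests on the C4 oxygen after silyl migration and the shift stalls. Fallback: the rearrangement is run without an anion. From 13, the tertiary hydroxyl is silylated with N-trimethylsilylimidazole to the trimethylsilyl ether F1, which is heated (degassed decalin, about 200 °C, base-washed glass) in a thermal siloxy-Cope rearrangement through the same chair to the trimethylsilyl enol ether F2. K2CO3 in methanol at 0 °C then releases 16, where the route is rejoined.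

Step 15. The bridge to be formed holds C5 and C10 on opposite faces of the oxolane, so the C5–C9 segment must stretch past the ring oxygen in the transition state. Ring strain may therefore stop the 5-exo attack and let other processes take over: 6-endo attack at the tertiary C10, methanolysis of the epoxide, hydride shift to a C1 ketone, or acid ionisation of the tertiary allylic C4–O bond, which would also scramble C4. Fallback: the ether is closed while C5–C7 are still a flexible ketone chain. From 17, PPTS in CH2Cl2/MeOH gives the bridged hydroxy ketone F3, and Et3SiOTf/2,6-lutidine gives its C10 silyl ether F4. The conditions of step 13 with 20 then give the keto enoate F5, and those of step 14 the bridged butenolide F6. PPTS in methanol removes both silyl groups and returns to the route at 26.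

Step 10. Only the outer face of each ring conformer is open and the conformers interconvert, so the face preferred by the catalyst may belong to a poorly populated conformer. The result would be poor facial selectivity or a slow reaction in which the ketone is consumed by side oxidation. Fallback: the epoxidation is postponed until the ring is rigid. From 16, the conditions of step 13 give the alkene keto enoate F7 and those of step 14 the alkene butenolide F8. In F8 the folded dienolide segment fixes the ring conformation, so mCPBA (NaHCO3, CH2Cl2, 0 °C) should epoxidise the exposed face of C1=C10 under substrate control and give 24.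

Step 14. The E isomer of acid 23 cannot reach the C6 oxygen, so incomplete E to Z equilibration would leave unclosed material. The enol may also be acylated with C4 on the wrong side of C5=C6. Fallback: the lactone is closed before the enol double bond is made. From 22, LiOH as in step 14 gives the acid mixture; irradiation (350 nm, benzene) isomerises the E acid, and the Z acid closes on the ketone to the lactol (6-hydroxy butenolide) F9. Methanesulfonyl chloride and Et3N then dehydrate F9 toward C5 and give 24.

## Further compounds

F1 | step 9 | trimethylsilyl ether of 13 | C[Si](C)(C)O[C@@]1(/C=C/OCc2ccc(OC)cc2)C[C@@](C)(O[Si](CC)(CC)CC)CC[C@H]1C(C)=C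
F2 | step 9 | trimethylsilyl C6–C7 enol ether of 16 | C[Si](C)(C)O/C1=C\[C@@H](OCc2ccc(OC)cc2)C/C(C)=C/CC[C@](C)(O[Si](CC)(CC)CC)C1
F3 | step 15 | (1S,4S,8S,10R)-1,4-epoxy-10-hydroxy-8-(4-methoxybenzyloxy) ten-membered C6 ketone | COc1ccc(CO[C@H]2C[C@@](C)(O)[C@@H]3CC[C@@](C)(CC(=O)C2)O3)cc1
F4 | step 15 | C10 triethylsilyl ether of F3 | COc1ccc(CO[C@H]2C[C@@](C)(O[Si](CC)(CC)CC)[C@@H]3CC[C@@](C)(CC(=O)C2)O3)cc1
F5 | step 15 | bridged methyl (Z)-keto enoate | COc1ccc(CO[C@H]2C[C@@](C)(O[Si](CC)(CC)CC)[C@@H]3CC[C@@](C)(CC(=O)/C2=C(\C(=O)OC)CO[Si](CC)(CC)CC)O3)cc1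
F6 | step 15 | bridged butenolide with C10 and C13 triethylsilyl ethers | COc1ccc(CO[C@H]2C[C@@](C)(O[Si](CC)(CC)CC)[C@@H]3CC[C@@](C)(/C=C4/OC(=O)C(CO[Si](CC)(CC)CC)=C24)O3)cc1
F7 | step 10 | alkene analogue of 22 (C1=C10 retained) | COc1ccc(CO[C@H]2C/C(C)=C/CC[C@](C)(O[Si](CC)(CC)CC)CC(=O)/C2=C(\C(=O)OC)CO[Si](CC)(CC)CC)cc1
F8 | step 10 | alkene analogue of 24 (C1=C10 retained) | COc1ccc(CO[C@H]2C/C(C)=C/CC[C@](C)(O[Si](CC)(CC)CC)/C=C3/OC(=O)C(CO[Si](CC)(CC)CC)=C23)cc1
F9 | step 14 | 6-hydroxy butenolide (lactol) from acid 23 (C6 epimers) | COc1ccc(CO[C@H]2C[C@@]3(C)O[C@@H]3CC[C@](C)(O[Si](CC)(CC)CC)CC4(O)OC(=O)C(CO[Si](CC)(CC)CC)=C24)cc1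
A1 | alternative 1 | thirteen-membered C8–O–C12 stannyl ether | CCCC[Sn](CCCC)(CCCC)[C@H]1C[C@@](C)(O[Si](CC)(CC)CC)[C@@H]2CC[C@@](C)(CC3(OCCO3)/C=C(/CO[Si](C)(C)C(C)(C)C)CO1)O2
A2 | alternative 1 | ten-membered C8 alcohol with exocyclic C11=C12 methylene | O[C@H]1C[C@@](C)(O[Si](CC)(CC)CC)[C@@H]2CC[C@@](C)(CC3(OCCO3)[C@@H]1C(=C)CO[Si](C)(C)C(C)(C)C)O2
A3 | alternative 2 | (Z)-β-iodoenone | CC[Si](CC)(CC)O[C@H]1C[C@@](C)(O)[C@@H]2CC[C@@](C)(CC(=O)/C1=C(\I)CO[Si](C)(C)C(C)(C)C)O2
A4 | alternative 2 | 8-triethylsilyl 13-tert-butyldimethylsilyl ether of the deacylated target | CC[Si](CC)(CC)O[C@H]1C[C@@](C)(O)[C@@H]2CC[C@@](C)(/C=C3/OC(=O)C(CO[Si](C)(C)C(C)(C)C)=C31)O2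
A5 | alternative 3 | eleven-membered C5–SO2–C6 sulfone (C6 epimers) | CC(C)(C)[Si](C)(C)O[C@H]1C[C@@](C)(O)[C@@H]2CC[C@@](C)(CS(=O)(=O)C3OC(=O)C(CO[Si](C)(C)C(C)(C)C)=C31)O2
A6 | alternative 3 | 8,13-bis(tert-butyldimethylsilyl) ether of the deacylated target | CC(C)(C)[Si](C)(C)O[C@H]1C[C@@](C)(O)[C@@H]2CC[C@@](C)(/C=C3/OC(=O)C(CO[Si](C)(C)C(C)(C)C)=C31)O2
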